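**Retrosynthetic overview**
1. The lactol carbon is set last: the racemic lactol is resolved as its (S)-1-phenylethyl acetal and released by hydrogenolysis; before that only a ring B methyl ether is removed.
2. The seven-membered dioxepinone ring is opened at two bonds at once, ring A carbon–C(=O) and ring A oxygen–ring B carbon, giving o-iodophenol 12 and fluoro aryl formate 9, whose formyl carbon already sits on the ring B oxygen.
3. Enabling feature: on ring A the acyl-bearing carbon and the ether oxygen are ortho, and atranol has a mirror plane through CHO and CH3, so iodination needs no regiocontrol. On ring B the ether carbon lies between the ester oxygen and the lactol carbon, which in base is a free ortho CHO that activates C–F for SNAr once the neighbouring oxygen is acylated.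
4. Ring B comes from 2,4,5-trifluorobenzonitrile by two SNAr steps, nitrile hydrolysis, carboxylate-directed ortho-lithiation/formylation and Duff formylation; ring A comes from atranol in two steps.
5. Ring order: both benzene rings are bought; the lactol (phthalide) ring closes in step 4 and the dioxepinone ring in step 9.

Key step: step 9

Assumption: the lactol carbon is a hemiacetal that can epimerise through the ring-opened 2-formylbenzoic acid, so it is carried as a racemate, fixed as a diastereomerically pure acetal and released only in the last step under neutral conditions, where it is taken to be configurationally stable in aprotic medium and as a solid.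

**Route**

Step 1
Reactants: 1 2,4,5-trifluorobenzonitrile
Product: 2 4-(tert-butoxy)-2,5-difluorobenzonitrile
Conditions: KOtBu (1.05 equiv), THF, −40 to 0 °C
Reagents that add atoms: potassium tert-butoxide, CC(C)(C)[O-].[K+]
Why: SNAr; the fluoride para to the nitrile and ortho to another fluorine is the most activated site, and the bulky alkoxide should avoid the ortho position.

Step 2
Reactants: 2 4-(tert-butoxy)-2,5-difluorobenzonitrile
Product: 3 4-(tert-butoxy)-5-fluoro-2-methoxybenzonitrile
Conditions: NaOMe (1.2 equiv), MeOH/THF, 50 °C
Reagents that add atoms: sodium methoxide, C[O-].[Na+]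
Why: second SNAr at the only remaining fluoride conjugated (ortho) to the nitrile; the 5-fluoride is meta to CN and next to a donor oxygen and should stay.

Step 3
Reactants: 3 4-(tert-butoxy)-5-fluoro-2-methoxybenzonitrile
Product: 4 4-(tert-butoxy)-5-fluoro-2-methoxybenzoic acid
Conditions: KOH, H2O/ethylene glycol, 130 °C; then cold 1 M HCl to pH 3
Reagents that add atoms: potassium hydroxide, [K+].[OH-]; water, O
Why: alkaline nitrile hydrolysis; the aryl ethers and the now unactivated aryl fluoride are stable to base.

Step 4
Reactants: 4 4-(tert-butoxy)-5-fluoro-2-methoxybenzoic acid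
Product: 7 rac-4-fluoro-3,5-dihydroxy-7-methoxyisobenzofuran-1(3H)-one, via dilithiated benzoate 5 (not isolated), via tert-butyl ether lactol 6 (not isolated)
Conditions: s-BuLi (2.2 equiv), TMEDA, THF, −78 °C; DMF, −78 °C; then 6 M HCl, THF, 50 °C
Reagents that add atoms: N,N-dimethylformamide, CN(C)C=O
Why: carboxylate-directed ortho-metalation, reinforced by the ortho fluorine, then formylation; the 2-formylbenzoic acid closes to the 3-hydroxyphthalide and the aqueous acid cleaves the aryl tert-butyl ether, with the lactol carbon formed as a racemate.

Step 5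
Reactants: 7 rac-4-fluoro-3,5-dihydroxy-7-methoxyisobenzofuran-1(3H)-one
Product: 8 rac-4-fluoro-3,5-dihydroxy-7-methoxy-1-oxo-1,3-dihydroisobenzofuran-6-carbaldehyde (CHO at C-6, between 5-OH and 7-OMe)
Conditions: hexamethylenetetramine (3 equiv), TFA, 80 °C; then 3 M HCl, 60 °C
Reagents that add atoms: hexamethylenetetramine, C1N2CN3CN1CN(C2)C3; water, O
Why: Duff formylation at the only free ring position, which is ortho to the free phenol and to the methoxy group; the lactol stays closed in acid.

Step 6
Reactants: 8 rac-4-fluoro-3,5-dihydroxy-7-methoxy-1-oxo-1,3-dihydroisobenzofuran-6-carbaldehyde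
Product: 9 rac-4-fluoro-6-formyl-7-methoxy-1-oxo-1,3-dihydroisobenzofuran-3,5-diyl diformate
Conditions: HCO2H/Ac2O (preformed acetic formic anhydride, 4 equiv), NaOAc (cat.), THF, 0 °C to rt; used crude
Reagents that add atoms: acetic formic anhydride, CC(=O)OC=O
Why: O-formylation of the phenol and the lactol hydroxyl with the mixed anhydride, in which formyl transfer is faster than acetyl transfer; the product is an electron-poor, doubly ortho-substituted aryl formate of the kind used as a CO surrogate.

Step 7
Reactants: 10 atranol (2,6-dihydroxy-4-methylbenzaldehyde)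
Product: 11 2,6-dihydroxy-3-iodo-4-methylbenzaldehyde
Conditions: NIS (1.0 equiv), MeCN, 0 °C
Reagents that add atoms: N-iodosuccinimide, O=C1CCC(=O)N1I
Why: electrophilic aromatic iodination of a resorcinol-type ring; the two open positions are equivalent by the mirror plane, so only mono- versus di-iodination has to be controlled.

Step 8
Reactants: 11 2,6-dihydroxy-3-iodo-4-methylbenzaldehyde
Product: 12 2-hydroxy-3-iodo-4-methyl-6-[(triisopropylsilyl)oxy]benzaldehyde
Conditions: TIPSCl (1.05 equiv), imidazole, CH2Cl2, 0 °C
Reagents that add atoms: chlorotriisopropylsilane, CC(C)[Si](Cl)(C(C)C)C(C)C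
Why: silylation with a bulky silyl chloride should take the hydroxyl flanked only by CHO and H, not the one wedged between CHO and iodine.

Step 9
Reactants: 12 2-hydroxy-3-iodo-4-methyl-6-[(triisopropylsilyl)oxy]benzaldehyde; 9 rac-4-fluoro-6-formyl-7-methoxy-1-oxo-1,3-dihydroisobenzofuran-3,5-diyl diformate
Product: 14 rac-depsidone methyl ether (target skeleton bearing OMe in place of the ring B phenol; racemic lactol), via fluoro depside 13 (not isolated)
Conditions: Pd(OAc)2 (5 mol %), Xantphos (7.5 mol %), Et3N (3 equiv, slow addition), DMF, sealed vessel, 60 °C; then CsF (1 equiv), 90 °C, same pot; 1 M HCl work-up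
Reagents that add atoms: none
Why: Et3N decarbonylates the aryl formate of 9 (the lactol formate follows by formyl transfer to the phenoxide), giving CO and the ring B phenoxide in the flask; Pd(0)/Xantphos adds oxidatively to the C–I bond of 12, CO inserts, and the aroyl–Pd is captured by that phenoxide to give depside 13, whose lactol is ring-opened in base to an o-formyl benzoate. The closest known reactions are the Pd/Xantphos esterification of aryl halides with aryl formates as CO surrogates (including hindered, electron-poor ones such as 2,4,6-trichlorophenyl formate) and the fluoride-mediated SNAr etherification of o-fluorobenzaldehydes with phenols or their silyl ethers. Fluoride then starts the second bond: the ring A phenoxide attacks the C–F carbon of ring B in a 7-exo-trig addition–elimination (Meisenheimer complex stabilised by the ortho CHO), which closes the seven-membered dioxepinone, and the expelled fluoride removes the TIPS group as TIPS–F, so fluoride acts only as a relay. No stereocentre is created; the lactol re-closes as a racemate on acidic work-up and is fixed in step 11. The step needs capture of the aroyl–Pd by the ring B phenoxide alone, which is secured by the TIPS ether on the only unhindered ring A hydroxyl, by the methyl ether on the second ring B oxygen and by a base that ionises the acidic ring B phenol far more than the chelated ring A hydroxyl; it also needs ester formation before ether formation, which follows because the C–F carbon is deactivated while its neighbour is a phenoxide and is switched on once that oxygen is acylated. Regiochemistry is fixed by the single C–I bond, the single C–F bond and the single free hydroxyl of 12.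

Step 10
Reactants: 14 rac-depsidone methyl ether
Product: 15 rac-1,4,10-trihydroxy-8-methyl-3,7-dioxo-1,3-dihydro-7H-2,6,12-trioxabenzo[5,6]cyclohepta[1,2-e]indene-5,11-dicarbaldehyde (racemic target)
Conditions: BCl3 (4 equiv), CH2Cl2, −78 to 0 °C; H2O quench
Reagents that add atoms: none
Why: chelation-assisted Lewis-acid demethylation of the aryl methyl ether flanked by the lactone carbonyl and the CHO group; the depsidone ester, the aldehydes and the lactol (after aqueous work-up) should survive.

Step 11
Reactants: 15 racemic target; 16 (S)-1-phenylethanol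
Product: 18 (1S)-lactol (S)-1-phenylethyl acetal of the target, via (1R)-epimeric acetal 17 (not isolated)
Conditions: 16 (3 equiv), PPTS (0.2 equiv), 4 Å MS, toluene, 60 °C; chromatography on silica; fractions holding epimer 17 returned unpurified to the same conditions
Reagents that add atoms: none
Why: acid-catalysed acetalisation of the 3-hydroxyphthalide (pseudo-acid) through its oxocarbenium ion forms both lactol epimers, which interconvert under the same PPTS conditions; the (S) lactol centre is set by taking out the (S,S)-diastereomer 18 by chromatography, while the (1R)-epimer 17 is not purified but sent back into the equilibration, where it should be converted into further 18.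

Step 12
Reactants: 18 (1S)-lactol (S)-1-phenylethyl acetal of the target
Product: 19 (1S)-1,4,10-trihydroxy-8-methyl-3,7-dioxo-1,3-dihydro-7H-2,6,12-trioxabenzo[5,6]cyclohepta[1,2-e]indene-5,11-dicarbaldehyde (target, CNP0296574.1)
Conditions: H2 (1 atm), 10% Pd/C, EtOAc, 20 °C; filtration and evaporation below 25 °C
Reagents that add atoms: none
Why: hydrogenolysis of a benzylic acetal, as in the release of free lactols from benzyl glycosides, cleaves only the O–CH(CH3)Ph bond, so the acetal carbon keeps its (S) configuration; chelated salicylaldehyde-type CHO groups are known to tolerate these conditions.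

**Compound list**
1 | 2,4,5-trifluorobenzonitrile | N#Cc1cc(F)c(F)cc1F | starting material
2 | 4-(tert-butoxy)-2,5-difluorobenzonitrile | N#Cc1cc(F)c(OC(C)(C)C)cc1F | intermediate
3 | 4-(tert-butoxy)-5-fluoro-2-methoxybenzonitrile | N#Cc1cc(F)c(OC(C)(C)C)cc1OC | intermediate
4 | 4-(tert-butoxy)-5-fluoro-2-methoxybenzoic acid | OC(=O)c1cc(F)c(OC(C)(C)C)cc1OC | intermediate
5 | lithium 4-(tert-butoxy)-5-fluoro-6-lithio-2-methoxybenzoate | [Li]OC(=O)c1c([Li])c(F)c(OC(C)(C)C)cc1OC | intermediate
6 | rac-5-(tert-butoxy)-4-fluoro-3-hydroxy-7-methoxyisobenzofuran-1(3H)-one | O=C1OC(O)c2c(F)c(OC(C)(C)C)cc(OC)c12 | intermediate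
7 | rac-4-fluoro-3,5-dihydroxy-7-methoxyisobenzofuran-1(3H)-one | O=C1OC(O)c2c(F)c(O)cc(OC)c12 | intermediate
8 | rac-4-fluoro-3,5-dihydroxy-7-methoxy-1-oxo-1,3-dihydroisobenzofuran-6-carbaldehyde | O=C1OC(O)c2c(F)c(O)c(C=O)c(OC)c12 | intermediate
9 | rac-4-fluoro-6-formyl-7-methoxy-1-oxo-1,3-dihydroisobenzofuran-3,5-diyl diformate | O=COC1OC(=O)c2c(OC)c(C=O)c(OC=O)c(F)c12 | intermediate
10 | atranol (2,6-dihydroxy-4-methylbenzaldehyde) | Cc1cc(O)c(C=O)c(O)c1 | starting material
11 | 2,6-dihydroxy-3-iodo-4-methylbenzaldehyde | Cc1cc(O)c(C=O)c(O)c1I | intermediate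
12 | 2-hydroxy-3-iodo-4-methyl-6-[(triisopropylsilyl)oxy]benzaldehyde | Cc1cc(O[Si](C(C)C)(C(C)C)C(C)C)c(C=O)c(O)c1I | intermediate
13 | rac-4-fluoro-6-formyl-3-hydroxy-7-methoxy-1-oxo-1,3-dihydroisobenzofuran-5-yl 3-formyl-2-hydroxy-6-methyl-4-[(triisopropylsilyl)oxy]benzoate (fluoro depside; ring-opened 2-formylbenzoate in base) | Cc1cc(O[Si](C(C)C)(C(C)C)C(C)C)c(C=O)c(O)c1C(=O)Oc1c(F)c2C(O)OC(=O)c2c(OC)c1C=O | intermediate
14 | rac-1,10-dihydroxy-4-methoxy-8-methyl-3,7-dioxo-1,3-dihydro-7H-2,6,12-trioxabenzo[5,6]cyclohepta[1,2-e]indene-5,11-dicarbaldehyde | Cc1cc(O)c(C=O)c2c1C(=O)Oc1c(C=O)c(OC)c3c(c1O2)C(O)OC3=O | intermediate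
15 | rac-1,4,10-trihydroxy-8-methyl-3,7-dioxo-1,3-dihydro-7H-2,6,12-trioxabenzo[5,6]cyclohepta[1,2-e]indene-5,11-dicarbaldehyde | Cc1cc(O)c(C=O)c2c1C(=O)Oc1c(C=O)c(O)c3c(c1O2)C(O)OC3=O | intermediate
16 | (S)-1-phenylethanol | C[C@H](O)c1ccccc1 | starting material
17 | (1R)-1-[(1S)-1-phenylethoxy] acetal, lactol epimer of 18 (formed in the equilibration and fed back into it) | Cc1cc(O)c(C=O)c2c1C(=O)Oc1c(C=O)c(O)c3c(c1O2)[C@H](O[C@@H](C)c1ccccc1)OC3=O | intermediate
18 | (1S)-1-[(1S)-1-phenylethoxy] acetal of the target (lactol carbon S, auxiliary S) | Cc1cc(O)c(C=O)c2c1C(=O)Oc1c(C=O)c(O)c3c(c1O2)[C@@H](O[C@@H](C)c1ccccc1)OC3=O | intermediate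
19 | (1S)-1,4,10-trihydroxy-8-methyl-3,7-dioxo-1,3-dihydro-7H-2,6,12-trioxabenzo[5,6]cyclohepta[1,2-e]indene-5,11-dicarbaldehyde | Cc1cc(O)c(C=O)c2c1C(=O)Oc1c(C=O)c(O)c3c(c1O2)[C@@H](O)OC3=O | target

**Step count and risks**
Total steps: 12. Longest linear sequence: 10 steps (steps 1–6, then 9–12, from compound 1); the ring A branch (steps 7–8) joins at step 9.

Steps most likely to fail:

1. Step 9. The aroyl–palladium may be captured by a ring A phenoxide or by the ring B carboxylate instead of the ring B phenoxide, the silyl ether may be lost too early, or the activated depside ester may undergo acyl transfer or hydrolysis before the ether closes. The fallback separates the two bond formations and uses the free phenol of ring B instead of its formate. It sets out from 12, which is hydroxycarbonylated (Pd(OAc)2, Xantphos, CO, H2O, Et3N) to 3-formyl-2-hydroxy-6-methyl-4-[(triisopropylsilyl)oxy]benzoic acid F1. F1 is coupled with the 5-hydroxyl of phenol 8 by the classical depside esterification (trifluoroacetic anhydride, toluene) to give depside 13, now isolated and purified. Ring closure of 13 with CsF in DMF then returns to the route at 14.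

2. Step 12. The aryl aldehydes may be over-reduced, the benzylic C–O bond on the phthalide side may be hydrogenolysed instead, or the freed lactol may epimerise through ring opening. The fallback replaces hydrogenolysis by a photochemical release and sets out from 15. Acetalisation of 15 with (S)-1-(2-nitrophenyl)ethanol (PPTS, toluene) and separation should give the (S)-lactol (S)-1-(2-nitrophenyl)ethyl acetal F2 beside its lactol epimer F3, which is re-equilibrated. Irradiation of F2 at 365 nm in dry MeCN cleaves the o-nitrobenzyl-type group by intramolecular hydrogen abstraction without touching the acetal carbon and returns to the route at 19.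

3. Step 4. Lithiation may occur between the two alkoxy groups instead of next to the carboxylate, the o-fluoroaryllithium may lose LiF to an aryne, or s-BuLi may add to the carboxylate. The fallback changes the directing group to a tertiary amide and sets out from 4. Conversion of 4 (SOCl2, then Et2NH) gives 4-(tert-butoxy)-N,N-diethyl-5-fluoro-2-methoxybenzamide F4. Amide-directed ortho-lithiation (s-BuLi, TMEDA, THF, −78 °C) and DMF quench give 4-(tert-butoxy)-N,N-diethyl-3-fluoro-2-formyl-6-methoxybenzamide F5. Heating F5 in aqueous HCl/AcOH hydrolyses the amide with participation of the formyl group, cleaves the tert-butyl ether and returns to the route at 7.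

Further compounds
F1 | step 9 | 3-formyl-2-hydroxy-6-methyl-4-[(triisopropylsilyl)oxy]benzoic acid | Cc1cc(O[Si](C(C)C)(C(C)C)C(C)C)c(C=O)c(O)c1C(=O)O
F2 | step 12 | (1S)-1-[(1S)-1-(2-nitrophenyl)ethoxy] acetal of the target | Cc1cc(O)c(C=O)c2c1C(=O)Oc1c(C=O)c(O)c3c(c1O2)[C@@H](O[C@@H](C)c1ccccc1[N+](=O)[O-])OC3=O
F3 | step 12 | (1R)-1-[(1S)-1-(2-nitrophenyl)ethoxy] acetal, lactol epimer of F2 | Cc1cc(O)c(C=O)c2c1C(=O)Oc1c(C=O)c(O)c3c(c1O2)[C@H](O[C@@H](C)c1ccccc1[N+](=O)[O-])OC3=O
F4 | step 4 | 4-(tert-butoxy)-N,N-diethyl-5-fluoro-2-methoxybenzamide | CCN(CC)C(=O)c1cc(F)c(OC(C)(C)C)cc1OC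
F5 | step 4 | 4-(tert-butoxy)-N,N-diethyl-3-fluoro-2-formyl-6-methoxybenzamide | CCN(CC)C(=O)c1c(C=O)c(F)c(OC(C)(C)C)cc1OC
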